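A closed, stirred vessel holds starting material and protic impurity in solution, with the solid partner still undissolved, and the same charge is run at different temperatures.

all flasks: starting material 0.020 M; protic impurity 0.0200 M; solid partner 0.0190 M; time 2.5 min

| flask | temperature | remark |
|---|---|---|
| north-west | 25 °C |  |
| south | 40 °C |  |
| west |  | at 25 °C until 30 s, from then on at 55 °C |
| north-east | 55 °C |  |

    starting material → open intermediate (k1 = 0.0089 s⁻¹, Ea1 = 89.0 kJ mol⁻¹)
    fresh partner → second intermediate (k2 = 0.0014 s⁻¹, Ea2 = 79.0 kJ mol⁻¹)
    open intermediate + second intermediate → product (k3 = 0.58 M⁻¹ s⁻¹, Ea3 = 37.0 kJ mol⁻¹)
    starting material + protic impurity → quenched substrate (k4 = 0.11 M⁻¹ s⁻¹, Ea4 = 58.0 kJ mol⁻¹)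
    solid partner ⇌ fresh partner, rate k5*(cs5 - [fresh partner]) while solid is left; crystals form when [fresh partner] > cs5 (cs5 = 7.6 mM, k5 = 0.12 s⁻¹)
    (constants at 25 °C)

- solid, in amounts per volume of the solution: solid partner
- the constants hold at 25 °C; other temperatures follow from the activation energies
- at the start none of the solid partner is in solution

- the flask with the highest amount of open intermediate, in percent of the starting material charged ("all alike" if they lie within 1.5 percentage points) (north-west / south / west / north-east / all alike)
- final open intermediate, as a percentage of the starting material charged, in north-west
- final open intermediate, as a percentage of the starting material charged, in south
- final open intermediate, as a percentage of the starting material charged, in west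
- final open intermediate, as a percentage of the starting material charged, in north-east

Starting material has two exits: it opens by itself, or the protic impurity quenches it. Open intermediate then waits for the second intermediate, which comes from the dissolved fresh partner, and the two make product.

My own reckoning covers the two exits. Divide the rate of opening by the rate of quenching, and the starting material drops out, but the protic impurity stays in, and quenching consumes it, so the ratio changes along the run. With the impurity held at its charge, this ratio (the selectivity factor) is the opening constant over the quenching constant times the impurity: 4.05 at 25 °C, 7.36 at 40 °C and 12.7 at 55 °C. The opening share, the part of the reacted starting material that opens, is this ratio over one plus itself: 80.2%, then 88.0%, then 92.7%. My reckoning stops there, since it puts no number on the loss to product.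

Two colleagues part at this point. The first says that open intermediate follows the opening share, which is higher in the hottest flask than in the others. Heat also cuts the opening time constant from 112 s to 4.22 s, against a run of 2.5 min. The opening speeds up 27 times from coldest to hottest and the product step 3.9 times, so the first colleague backs north-east.

The second answers that the loss needs two steps in series. The making of second intermediate speeds up 18.4 times, so the two together gain 71.8, more than the opening gains. The second colleague's forecast, which is not my shares, reads 62.3% in north-west, 68.5% in south, 32% in west and 27% in north-east, with south highest, because when hot the second intermediate “forms fast enough to consume most of the open intermediate”.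

The simulation gives 67.8% in south, higher than 63.0% in north-west, 30.4% in west and 26.1% in north-east, and the second colleague wins. South, with conversion at >99.9%, holds 20.8% product, and open intermediate plus product come to 88.6% against its opening share of 88.0%, which was reckoned with the impurity at its charge, while at the end the impurity stands at 88.7% of that charge. The first colleague keeps the cold end: north-west, with 2.47% product, stands below south. North-east has an opening share of 92.7% and ends with 26.1% open intermediate beside 66.8% product.

The rate constants belong to no real substance.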